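**Remark on the chemistry (assumption):** the target is achiral; Z for 10–12 means carboxyl or ester cis to the aryloxy oxygen, and any E isomer formed in step 5 is assumed to be carried along and to converge under the acid of step 7. The connectivity of 11 and 13 was rechecked atom by atom against the target and needs no correction.

## Structural features

The target is a flavone: benzene ring A is fused to the γ-pyranone ring C (O1, C2, C3, C4=O, C4a, C8a), and ring B is attached at C2 through the C2–C1' bond. Ring A is fully substituted (OH at C5, OMe at C6, C7 and C8), and ring B carries a hydroquinone pair (OH at C2' and C5') with OMe at C4'. There is no stereocentre, so none stand next to each other; the only stereochemical element on the way is the geometry of an acyclic enol ether alkene. The fragile groups are the ring B hydroquinone (air oxidation to the quinone, above all in base), the 2'-OH next to the pyranone (in hot base or aqueous acid ring C can open to a 1,3-diketone and close again through O2'), and, in the intermediates, an acid-labile enol ether. The real difficulty is not the skeleton but telling seven oxygens apart: one of four on ring A and two of three on ring B must end as free hydroxyl, and a pentaoxygenated ring A must be assembled without regiochemical doubt. The key step exploits that in a 2,3,4,5-tetramethoxyphenyl ether the carbon that becomes C4a is the only ring A carbon bearing hydrogen, ortho to O5 and O1 and para to O7, so the C4 acyl carbon can bond at one place only. The end game exploits the peri relationship of the C4 carbonyl and O5, which singles out the C5 methyl ether by chelation, and the secondary-alkyl character of the ring B isopropyl ethers.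

## Logic of the disconnections

**14 to 13.** The bonds cut are the three oxygen–alkyl bonds at O5 (methyl), O2' and O5' (isopropyl). The free hydroxyls are the fragile part of 14 and are best masked to the end, and the masks are chosen so that one Lewis acid removes all three. The gain is that 13 has no free hydroxyl and a ring A with four like substituents. The demand is that the forward step cleaves exactly one of five methyl ethers, which needs chelation control at low temperature and exclusion of air.

**13 to 11 (through 12).** The bond cut is C4–C4a, which opens ring C. The cut is made there because C4a is the only unsubstituted carbon of ring A in 11, so the forward acylation has one possible site and all five ring A oxygens are in place beforehand. The gain is that the bicyclic core becomes an open diaryl enol ether acid. The demand is a carboxyl cis to the aryloxy group (or able to become so) and an activation that is anhydrous and free of strong Lewis acid, so that the isopropyl ethers survive. The isopropyl ethers are kept as the ring B masks because they survive that acid, fall to the same reagent as the C5 methyl ether, and release no benzylic cation that could alkylate the electron-rich rings.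

**11 to 10.** The bond cut is the oxygen–ethyl bond of an ester, a functional group change. It is needed because a carboxylate would deactivate the alkyne in the conjugate addition that precedes it. There is no gain in skeleton; the ester is the activating group. The demand is that hydrolysis must not displace the aryloxy group from C2 of the vinylogous carbonate and that acidification spares the enol ether.

**10 to 9 and 4.** The bond cut is O1–C2. It is a heteroatom–carbon bond at the electrophilic β-carbon of an ynoate, and it divides the molecule into a ring A half and a ring B half of similar size. The demand is regioselective attack at the aryl-bearing alkyne carbon by a hindered phenoxide, with anti protonation to give the Z alkene.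

**9 to 7 and 8.** The bond cut is C1'–C2, an aryl–alkynyl bond. A cross-coupling makes it, and all three carbons of ring C then arrive in one piece with 8. Ring B is reduced to an aryl iodide. The demand is that the coupling outruns base-induced oligomerisation of 8.

**7 to 6 to 5.** The bonds cut are C1'–I and then the two oxygen–isopropyl bonds. The carbon para to the methoxy group and ortho to one isopropoxy group is the most nucleophilic unhindered position of 6, so the halogen goes where ring C must be attached. The gain is arrival at 5, in which the three ring B oxygens are already placed and the one that stays methylated is already distinguished. The demand is clean monoiodination without oxidation of the hydroquinone diether.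

**4 to 1 (through 2 and 3).** The bond cut is the carbon–oxygen bond of the phenol (the future C8a–O1). The two ring hydrogens of 1 are equivalent and each is ortho to a methoxy group, so metalation can occur only there. The gain is that all four ring A methoxy groups come from a commercial arene in one operation. The demand is oxidation of the carbon–boron bond without oxidising the electron-rich ring.

## Other disconnections considered

**Alternative 1:** The cut is the C2–C1' bond between rings C and B, made after ring B has been tied to C3 through an aryl ester. In the forward key step, ester A1 (4-(benzyloxy)-2-bromo-5-methoxyphenyl 5,6,7,8-tetramethoxy-4-oxo-4H-chromene-3-carboxylate) would be heated with Pd(OAc)2, tricyclohexylphosphine and K2CO3. Zerovalent palladium inserts into the C–Br bond, C2–H is palladated by concerted metalation–deprotonation, and reductive elimination from divalent palladium closes the six-membered lactone of A2 (the 5'-benzyloxy-4',5,6,7,8-pentamethoxyflavone bridged from C3 to O2' by a carbonyl group).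
- In its favour: the tether leaves C2 as the only carbon the aryl group can reach, the 2'-oxygen arrives as the lactone oxygen and is told apart from the benzylated 5'-oxygen, and no alkene geometry arises. On the last point it is better than the chosen plan; on regiochemical certainty it is its equal.
- Against it here: the aryl ester of a chromone-3-carboxylic acid is an activated acyl donor and C2 of such a chromone is a strong Michael acceptor, so carbonate or liberated phenoxide could cleave the ester or open ring C at the temperature direct arylation needs. Oxidative addition into an electron-rich bromide is slow. After the key step the lactone must be hydrolysed and the C3 carboxyl removed to reach A3 (5'-(benzyloxy)-2'-hydroxy-4',5,6,7,8-pentamethoxyflavone), followed by hydrogenolysis and the same C5 demethylation as in step 8.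
- Comparison: both plans draw ring A from 4, but the alternative installs and then deletes a carbon at C3, and its differentiation of O2' from O5' is not needed because both end as hydroxyl. Mechanistically it relies on organometallic C–H functionalisation beside a base-sensitive pyranone, the chosen plan on an electrophilic substitution with one possible site. It should need about three steps after its key step against one, and some four or five more overall.

**Alternative 2:** The cut runs through ring B itself, at C1'–C2' and C5'–C6'. In the forward key step, alkyne A4 (2-ethynyl-5,6,7,8-tetramethoxy-4H-chromen-4-one) and diene A5 (4-methoxy-2-(trimethylsilyloxy)furan) would undergo a Diels–Alder reaction across the furan 2- and 5-positions. The oxygen bridge then opens, the ring aromatises and the silyl group is lost on work-up, giving A6 (2',5'-dihydroxy-4',5,6,7,8-pentamethoxyflavone).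
- In its favour: ring B appears with its final substitution and without any protecting group, which is better than the chosen plan in protecting-group economy. The regiochemistry is electronically matched, since the most nucleophilic furan terminus (C5, vinylogous to the silyl ketene acetal and β to the methoxy group) pairs with the terminal alkyne carbon, the electrophilic end of the ynone-like acceptor. One step (C5 demethylation) would remain after the key step, equal to the chosen plan.
- Against it here: silyloxyfurans tend to react with such acceptors as vinylogous Mukaiyama–Michael donors, so a stepwise conjugate addition that stops at a butenolide is a likely diversion. A4 is a polyfunctional Michael acceptor prone to oligomerise, and making it from 4 would take several steps with an uncertain ring closure. The last step would expose an unprotected hydroquinone to a Lewis acid.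
- Comparison: structurally it is the most direct way to the ring B pattern, but ring A and ring C must be complete before the key step. Mechanistically a pericyclic step with a polar escape route stands against a polar step with a single possible site. Overall length should be similar or slightly greater, with weaker precedent for the key step on this acceptor class.

**Alternative 3:** The cut is in ring A, at C5–C4a (and one step earlier at C8–C8a). In the forward key step, heating cyclobutenone A7 (racemic 2,3,4-trimethoxy-4-[6-(2,5-bis(benzyloxy)-4-methoxyphenyl)-4-oxo-4H-pyran-2-yl]cyclobut-2-en-1-one) would open the four-membered ring to a dienylketene, the methoxy group turning outward and the pyranonyl group inward. The ketene carbon then bonds to the adjacent pyranone CH in a six-electron electrocyclisation, and tautomerisation gives A8 (2',5'-bis(benzyloxy)-5-hydroxy-4',6,7,8-tetramethoxyflavone).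
- In its favour: the 5-OH is delivered free and already distinct from the three ring A methoxy groups, which all come from dimethyl squarate A9. No selective demethylation is needed, and on this point it is better than the chosen plan. The step is thermal and reagent-free, and one step (hydrogenolysis with H2 and Pd/C) would remain after it, equal to the chosen plan.
- Against it here: A7 requires pyranone A10 (2-[2,5-bis(benzyloxy)-4-methoxyphenyl]-4H-pyran-4-one) to be metallated at C6, added to one carbonyl of A9, and the hindered tertiary alkoxide to be methylated. 4-Pyranones are attacked by organolithium reagents at C4 and at C2 or C6, and deprotonation beside the ring oxygen (for example with lithium 2,2,6,6-tetramethylpiperidide) is poorly precedented. A10 itself needs several steps, and the electrocyclisation has to engage a double bond that is part of a vinylogous ester.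
- Comparison: both plans place every ring A oxygen without ambiguity, by different means. Mechanistically a pericyclic cascade stands against a Friedel–Crafts closure. The alternative should be three or four steps longer, with its weakest step early in the sequence.

Key step: step 7

## Route

Step 1
Reactants: 1 1,2,3,4-tetramethoxybenzene
Product: 4 2,3,4,5-tetramethoxyphenol, via aryllithium 2 (not isolated), via dimethyl arylboronate 3 (not isolated)
Conditions: n-BuLi, TMEDA, THF, 0 °C; B(OMe)3, −78 °C → rt; AcOH, 30% H2O2, 0 °C → rt
Reagents that add atoms: hydrogen peroxide, OO
Why: Directed ortho-metalation can only occur at the two equivalent ring C–H positions of 1, each flanked by a methoxy group; the aryllithium is borylated and the C–B bond is oxidised by peroxide with 1,2-shift of the aryl group from boron to oxygen (lithiation–borylation–oxidation), which gives the phenol in one flask in place of a formylation and Baeyer–Villiger pair.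

Step 2
Reactants: 5 2-methoxyhydroquinone
Product: 6 1,4-diisopropoxy-2-methoxybenzene
Conditions: 2-bromopropane (excess), K2CO3, DMF, 60 °C, N2
Reagents that add atoms: 2-bromopropane, CC(C)Br
Why: Double Williamson etherification of the two phenolic hydroxyls; excess secondary bromide makes up for E2 loss and exclusion of air keeps the hydroquinone anion from oxidising.

Step 3
Reactants: 6 1,4-diisopropoxy-2-methoxybenzene
Product: 7 1-iodo-2,5-diisopropoxy-4-methoxybenzene
Conditions: NIS, TFA (cat.), MeCN, 0 °C → rt, dark
Reagents that add atoms: N-iodosuccinimide, O=C1CCC(=O)N1I
Why: Electrophilic aromatic iodination; the carbon para to the methoxy group and ortho to one isopropoxy group is activated by two oxygens and unhindered, whereas the carbon between two alkoxy groups is shielded and the third is activated by one oxygen only, as in the halogenation of 1,2,4-trialkoxybenzenes.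

Step 4
Reactants: 7 1-iodo-2,5-diisopropoxy-4-methoxybenzene, 8 ethyl propiolate (ethyl prop-2-ynoate)
Product: 9 ethyl 3-(2,5-diisopropoxy-4-methoxyphenyl)prop-2-ynoate
Conditions: Pd(PPh3)2Cl2 (cat.), CuI (cat.), K2CO3, THF, 65 °C, slow addition of 8 (excess)
Reagents that add atoms: none
Why: Sonogashira-type coupling of an aryl iodide with an alkyl propiolate under inorganic-base conditions: zerovalent palladium inserts into the C–I bond, the copper acetylide of 8 transmetalates and reductive elimination forms the aryl–alkynyl bond; a carbonate base in place of an amine and slow addition of 8 hold back conjugate addition and oligomerisation of the propiolate.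

Step 5
Reactants: 9 ethyl 3-(2,5-diisopropoxy-4-methoxyphenyl)prop-2-ynoate, 4 2,3,4,5-tetramethoxyphenol
Product: 10 ethyl (Z)-3-(2,5-diisopropoxy-4-methoxyphenyl)-3-(2,3,4,5-tetramethoxyphenoxy)acrylate
Conditions: K2CO3, DMF, 90 °C, N2
Reagents that add atoms: none
Why: Base-mediated oxa-Michael addition of a phenoxide to an ynoate: the phenoxide of 4 attacks the β-carbon (the future C2) and the allenolate is protonated anti, which places the ester cis to the aryloxy group (Z); any E isomer is carried on because step 7 equilibrates the push–pull alkene.

Step 6
Reactants: 10 ethyl (Z)-3-(2,5-diisopropoxy-4-methoxyphenyl)-3-(2,3,4,5-tetramethoxyphenoxy)acrylate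
Product: 11 (Z)-3-(2,5-diisopropoxy-4-methoxyphenyl)-3-(2,3,4,5-tetramethoxyphenoxy)acrylic acid
Conditions: LiOH·H2O, THF/MeOH/H2O, 40 °C; then 1 M HCl to pH 3, 0 °C
Reagents that add atoms: lithium hydroxide, [Li+].[OH-]
Why: Saponification by acyl–oxygen cleavage at mild temperature; the donor-substituted β-carbon is a poor acceptor, so hydroxide should attack the ester carbonyl and not displace the aryloxide, and cold acidification to pH 3 spares the enol ether.

Step 7
Reactants: 11 (Z)-3-(2,5-diisopropoxy-4-methoxyphenyl)-3-(2,3,4,5-tetramethoxyphenoxy)acrylic acid
Product: 13 2',5'-diisopropoxy-4',5,6,7,8-pentamethoxyflavone, via mixed trifluoroacetic anhydride 12 (not isolated)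
Conditions: TFAA, CH2Cl2, 0 °C → rt (TfOH cat. if slow)
Reagents that add atoms: none
Why: TFAA converts the acid into the mixed anhydride 12, which ionises to an acylium ion that is stabilised as a vinylogous carbonate cation by the enol ether oxygen and by ring B. The acyl carbon attacks C4a of ring A and the Wheland intermediate loses a proton to trifluoroacetate, forming C4–C4a and the γ-pyranone. The closest known reaction type is the acid-mediated cyclodehydration of β-aryloxycinnamic acids to flavones (Ruhemann-type), an intramolecular Friedel–Crafts acylation. Ring C closes in a six-membered mode, exo with respect to the acylium carbon and endo with respect to the attacked C4a=C8a arene bond. No stereocentre is formed. Site selectivity is secured by the substrate: C4a is the only unsubstituted carbon of ring A and is ortho to O5 and O1 and para to O7, whereas closure onto C6' of ring B would need the E geometry, would give a five-membered indenone and would engage a carbon activated by one oxygen only. The Z acid has the carboxyl cis to the aryloxy group as required, and any E isomer equilibrates by reversible protonation at C3, which makes C2 an oxocarbenium centre with free rotation, and is drained through the Z form. No strong Lewis acid is present, so the isopropyl and methyl ethers should survive, and water is excluded so that the enol ether is not hydrolysed.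

Step 8
Reactants: 13 2',5'-diisopropoxy-4',5,6,7,8-pentamethoxyflavone
Product: 14 5,2',5'-trihydroxy-6,7,8,4'-tetramethoxyflavone (target)
Conditions: BCl3 (excess), CH2Cl2, −78 → 0 °C; then H2O, 0 °C, degassed solvents, Na2S2O4 wash
Reagents that add atoms: none
Why: BCl3 cleaves the two isopropyl ethers by ionisation of the secondary alkyl–oxygen bond at low temperature and cleaves the C5 methyl ether through the six-membered chelate of boron with O5 and the C4 carbonyl, which delivers chloride to that methyl group only; the other four methyl ethers have neither feature below 0 °C, and hydrolysis of the aryl borates releases the three phenols (chelation-controlled Lewis-acid dealkylation).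

## Compound list

1 | 1,2,3,4-tetramethoxybenzene | COc1ccc(OC)c(OC)c1OC | starting material
2 | (2,3,4,5-tetramethoxyphenyl)lithium | [Li]c1cc(OC)c(OC)c(OC)c1OC | intermediate
3 | dimethyl (2,3,4,5-tetramethoxyphenyl)boronate | COB(OC)c1cc(OC)c(OC)c(OC)c1OC | intermediate
4 | 2,3,4,5-tetramethoxyphenol | COc1cc(O)c(OC)c(OC)c1OC | intermediate
5 | 2-methoxyhydroquinone (2-methoxybenzene-1,4-diol) | COc1cc(O)ccc1O | starting material
6 | 1,4-diisopropoxy-2-methoxybenzene | COc1cc(OC(C)C)ccc1OC(C)C | intermediate
7 | 1-iodo-2,5-diisopropoxy-4-methoxybenzene | COc1cc(OC(C)C)c(I)cc1OC(C)C | intermediate
8 | ethyl propiolate (ethyl prop-2-ynoate) | CCOC(=O)C#C | starting material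
9 | ethyl 3-(2,5-diisopropoxy-4-methoxyphenyl)prop-2-ynoate | CCOC(=O)C#Cc1cc(OC(C)C)c(OC)cc1OC(C)C | intermediate
10 | ethyl (Z)-3-(2,5-diisopropoxy-4-methoxyphenyl)-3-(2,3,4,5-tetramethoxyphenoxy)acrylate | COc1cc(O/C(=C\C(=O)OCC)c2cc(OC(C)C)c(OC)cc2OC(C)C)c(OC)c(OC)c1OC | intermediate
11 | (Z)-3-(2,5-diisopropoxy-4-methoxyphenyl)-3-(2,3,4,5-tetramethoxyphenoxy)acrylic acid | COc1cc(O/C(=C\C(=O)O)c2cc(OC(C)C)c(OC)cc2OC(C)C)c(OC)c(OC)c1OC | intermediate
12 | (Z)-3-(2,5-diisopropoxy-4-methoxyphenyl)-3-(2,3,4,5-tetramethoxyphenoxy)acrylic trifluoroacetic anhydride | COc1cc(O/C(=C\C(=O)OC(=O)C(F)(F)F)c2cc(OC(C)C)c(OC)cc2OC(C)C)c(OC)c(OC)c1OC | intermediate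
13 | 2',5'-diisopropoxy-4',5,6,7,8-pentamethoxyflavone (2-(2,5-diisopropoxy-4-methoxyphenyl)-5,6,7,8-tetramethoxy-4H-chromen-4-one) | COc1cc(OC(C)C)c(-c2cc(=O)c3c(OC)c(OC)c(OC)c(OC)c3o2)cc1OC(C)C | intermediate
14 | 5,2',5'-trihydroxy-6,7,8,4'-tetramethoxyflavone (2-(2,5-dihydroxy-4-methoxyphenyl)-5-hydroxy-6,7,8-trimethoxy-4H-chromen-4-one) | COc1cc(O)c(-c2cc(=O)c3c(O)c(OC)c(OC)c(OC)c3o2)cc1O | target

## Step count and risk

Total: 8 steps. Longest linear sequence: 7 steps (5 → 6 → 7 → 9 → 10 → 11 → 13 → 14, steps 2 to 8); the other branch (1 → 4, step 1) joins at step 5.

**Step 7 (key step).** The acylium ion is strongly stabilised, so ring closure may be slow, and during that time adventitious water can hydrolyse the enol ether (fragmentation to 4 and a β-keto acid that decarboxylates) or the E isomer can divert to the indenone. Fallback, closing ring C from the other side (O1–C2 last), setting out from 4 and 6 and coming back at 13: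
- C-acetylation of 4 at its only free carbon (Ac2O, BF3·OEt2, AcOH, 70 °C, by way of the O-acetate and Fries shift) should give 1-(2-hydroxy-3,4,5,6-tetramethoxyphenyl)ethan-1-one F1.
- Vilsmeier–Haack formylation of 6 (POCl3, DMF), at the same carbon as the iodination, should give 2,5-diisopropoxy-4-methoxybenzaldehyde F2.
- Claisen–Schmidt condensation of the two (KOH, EtOH, rt) should give (E)-3-(2,5-diisopropoxy-4-methoxyphenyl)-1-(2-hydroxy-3,4,5,6-tetramethoxyphenyl)prop-2-en-1-one F3.
- Oxidative cyclisation with I2 (cat.) in DMSO at 120 °C should give 13.

**Step 4.** Base-induced oligomerisation of 8, or conjugate addition of its acetylide to a second molecule, may outrun transmetalation, and oxidative addition into the electron-rich, ortho-substituted iodide is not fast. Fallback, introducing a non-electrophilic acetylene and adding the ester carbon afterwards, setting out from 7 and coming back at 9: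
- Sonogashira coupling with trimethylsilylacetylene (Pd(PPh3)2Cl2, CuI, Et3N, 50 °C) should give [(2,5-diisopropoxy-4-methoxyphenyl)ethynyl]trimethylsilane F4.
- K2CO3 in MeOH should give 1-ethynyl-2,5-diisopropoxy-4-methoxybenzene F5.
- n-BuLi in THF at −78 °C should give lithium (2,5-diisopropoxy-4-methoxyphenyl)acetylide F6, which is quenched with ethyl chloroformate to give 9.

**Step 5.** Conjugate addition may be slow because the β-carbon of 9 is deactivated by the donor ring B and shielded by the ortho isopropoxy group, while the phenoxide of 4 is hindered by its ortho methoxy group; long heating in base invites ester cleavage and oxidation of the phenoxide. Fallback, replacing conjugate addition by a copper-catalysed vinylic C–O coupling, setting out from 9 and 4 and coming back at 10: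
- Anti hydroiodination of 9 (NaI, AcOH, 100 °C) should give ethyl (Z)-3-iodo-3-(2,5-diisopropoxy-4-methoxyphenyl)acrylate F7.
- Coupling with 4 (CuI, N,N-dimethylglycine, Cs2CO3, dioxane, 90 °C), with retention of geometry, should give 10.

**Step 6.** Hydroxide may add to the aryloxy-bearing carbon of the vinylogous carbonate and expel the aryloxide of 4, or the enol ether may be hydrolysed during acidification. Fallback, using an ester that is removed by acid without water, setting out from 7 and 4 and coming back at 11:
- Coupling of 7 with tert-butyl propiolate under the conditions of step 4 should give tert-butyl 3-(2,5-diisopropoxy-4-methoxyphenyl)prop-2-ynoate F8.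
- Addition of 4 as in step 5 should give tert-butyl (Z)-3-(2,5-diisopropoxy-4-methoxyphenyl)-3-(2,3,4,5-tetramethoxyphenoxy)acrylate F9.
- TFA in CH2Cl2 at 0 °C, with Et3SiH as cation trap, should release 11, which can be treated with TFAA in the same flask.

**Step 8.** Over-dealkylation is the main danger: on warming, boron bound to the phenolate at O5 or O5' can deliver chloride to the neighbouring methyl ether at C6 or C4'. Cleavage at the hindered 2'-position may also lag, and the hydroquinone can oxidise in air during work-up. Fallback, separating the two kinds of dealkylation by mechanism, setting out from 13 and coming back at 14: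
- Brønsted-acid demethylation (conc. HCl, EtOH, 80 °C), in which only the methyl ether peri to the protonated C4 carbonyl is activated toward chloride, should give 5-hydroxy-2',5'-diisopropoxy-4',6,7,8-tetramethoxyflavone F10.
- A short exposure to BCl3 at −78 °C, where only secondary alkyl ethers ionise, followed by the reductive aqueous work-up, should give 14.

## Further compounds

F1 | step 7 | 1-(2-hydroxy-3,4,5,6-tetramethoxyphenyl)ethan-1-one | CC(=O)c1c(O)c(OC)c(OC)c(OC)c1OC
F2 | step 7 | 2,5-diisopropoxy-4-methoxybenzaldehyde | COc1cc(OC(C)C)c(C=O)cc1OC(C)C
F3 | step 7 | (E)-3-(2,5-diisopropoxy-4-methoxyphenyl)-1-(2-hydroxy-3,4,5,6-tetramethoxyphenyl)prop-2-en-1-one | COc1cc(OC(C)C)c(/C=C/C(=O)c2c(O)c(OC)c(OC)c(OC)c2OC)cc1OC(C)C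
F4 | step 4 | [(2,5-diisopropoxy-4-methoxyphenyl)ethynyl]trimethylsilane | COc1cc(OC(C)C)c(C#C[Si](C)(C)C)cc1OC(C)C
F5 | step 4 | 1-ethynyl-2,5-diisopropoxy-4-methoxybenzene | COc1cc(OC(C)C)c(C#C)cc1OC(C)C
F6 | step 4 | lithium (2,5-diisopropoxy-4-methoxyphenyl)acetylide | [Li]C#Cc1cc(OC(C)C)c(OC)cc1OC(C)C
F7 | step 5 | ethyl (Z)-3-iodo-3-(2,5-diisopropoxy-4-methoxyphenyl)acrylate | CCOC(=O)/C=C(\I)c1cc(OC(C)C)c(OC)cc1OC(C)C
F8 | step 6 | tert-butyl 3-(2,5-diisopropoxy-4-methoxyphenyl)prop-2-ynoate | COc1cc(OC(C)C)c(C#CC(=O)OC(C)(C)C)cc1OC(C)C
F9 | step 6 | tert-butyl (Z)-3-(2,5-diisopropoxy-4-methoxyphenyl)-3-(2,3,4,5-tetramethoxyphenoxy)acrylate | COc1cc(O/C(=C\C(=O)OC(C)(C)C)c2cc(OC(C)C)c(OC)cc2OC(C)C)c(OC)c(OC)c1OC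
F10 | step 8 | 5-hydroxy-2',5'-diisopropoxy-4',6,7,8-tetramethoxyflavone | COc1cc(OC(C)C)c(-c2cc(=O)c3c(O)c(OC)c(OC)c(OC)c3o2)cc1OC(C)C
A1 | alternative 1 | 4-(benzyloxy)-2-bromo-5-methoxyphenyl 5,6,7,8-tetramethoxy-4-oxo-4H-chromene-3-carboxylate | COc1cc(OC(=O)c2coc3c(OC)c(OC)c(OC)c(OC)c3c2=O)c(Br)cc1OCc1ccccc1
A2 | alternative 1 | 5'-benzyloxy-4',5,6,7,8-pentamethoxyflavone bridged from C3 to O2' by a carbonyl group (chromeno[4,3-b]chromene-6,7-dione core) | O=C1Oc2cc(OC)c(OCc3ccccc3)cc2-c2oc3c(OC)c(OC)c(OC)c(OC)c3c(=O)c21
A3 | alternative 1 | 5'-(benzyloxy)-2'-hydroxy-4',5,6,7,8-pentamethoxyflavone | COc1cc(O)c(-c2cc(=O)c3c(OC)c(OC)c(OC)c(OC)c3o2)cc1OCc1ccccc1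
A4 | alternative 2 | 2-ethynyl-5,6,7,8-tetramethoxy-4H-chromen-4-one | C#Cc1cc(=O)c2c(OC)c(OC)c(OC)c(OC)c2o1
A5 | alternative 2 | 4-methoxy-2-(trimethylsilyloxy)furan | COc1coc(O[Si](C)(C)C)c1
A6 | alternative 2 | 2',5'-dihydroxy-4',5,6,7,8-pentamethoxyflavone | COc1cc(O)c(-c2cc(=O)c3c(OC)c(OC)c(OC)c(OC)c3o2)cc1O
A7 | alternative 3 | racemic 2,3,4-trimethoxy-4-[6-(2,5-bis(benzyloxy)-4-methoxyphenyl)-4-oxo-4H-pyran-2-yl]cyclobut-2-en-1-one | COC1=C(OC)C(OC)(c2cc(=O)cc(-c3cc(OCc4ccccc4)c(OC)cc3OCc3ccccc3)o2)C1=O
A8 | alternative 3 | 2',5'-bis(benzyloxy)-5-hydroxy-4',6,7,8-tetramethoxyflavone | COc1cc(OCc2ccccc2)c(-c2cc(=O)c3c(O)c(OC)c(OC)c(OC)c3o2)cc1OCc1ccccc1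
A9 | alternative 3 | dimethyl squarate (3,4-dimethoxycyclobut-3-ene-1,2-dione) | COC1=C(OC)C(=O)C1=O
A10 | alternative 3 | 2-[2,5-bis(benzyloxy)-4-methoxyphenyl]-4H-pyran-4-one | COc1cc(OCc2ccccc2)c(-c2cc(=O)cco2)cc1OCc1ccccc1
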